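## Analysis of the target

The target is an ester of two isoprenoid halves. The alcohol half is a bicyclic lactone acid: a cyclohexane (ring A, C1–C6) cis-fused through C5 and C6 to a seven-membered unsaturated lactone (ring B: C5–C7(=O)–O8–C9H2–C10=C11–C6) with the free carboxyl group on C10. C1 bears isopropyl, and C4 is a tertiary carbinol whose CH2O arm is acylated. The acid half is (E)-2-(hydroxymethyl)-3-[(1R,6S)-3-(hydroxymethyl)-6-isopropylcyclohex-2-en-1-yl]acrylic acid (ring carbons C1'–C6', acrylate carbons Cα and Cβ).

Ring A holds four contiguous stereocentres (C1 R, C4 S, C5 R, C6 S in these labels). The isopropyl group on C1 is trans to the C6–C11 bond, the C5–C7 bond is cis to C6–C11, and the C4 hydroxyl is cis to C7. In the acid half the side chain on C1' and the isopropyl group on C6' are cis, so the two halves have opposite relative configuration at the isopropyl-bearing pair and need separate stereochemical solutions.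

Sensitive sites are:
- the lactone, an allylic ester of a 2-(acyloxymethyl)acrylic acid, open to SN2' attack by nucleophilic amines or phosphines and to ionisation by zerovalent palladium;
- the β-hydroxy ester at C4 (retro-aldol, dehydration) and the epimerisable C5–H;
- the doubly allylic C1'–H of the acid half, which is γ to the ester.

The difficulty lies in ring A, with a tertiary carbinol next to two ring-fusion centres, in placing O8 between C7 and C9, in telling five oxygen functions apart, and in acylating a neopentyl-type primary hydroxyl.

The plan rests on one feature: C5 and C6 carry cis carbon branches (C7 and C11), both trans to the isopropyl group on C1, and C7, C9, C10, C11 plus the carboxyl carbon form a 2-methylbutadiene unit. This is the imprint of a diene that has added across the C=C bond of 4-isopropylcyclohex-2-enone on the face opposite to isopropyl.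

## Retrosynthetic reasoning

**Ester bond and end-game.** The only acyclic link between the halves is the ester C–O bond at the C4 CH2O arm. Cutting it last gives the diol aldehyde 18 and the bis-silylated acid 38, so the route is convergent. The tertiary hydroxyl of 18 cannot compete in acylation. The C10 carboxyl is carried as an aldehyde through the coupling (40), raised to the acid by a Pinnick oxidation (41), and the two silyl ethers are removed last to give 42. This avoids a separate carboxyl protecting group.

**C10 carboxyl from a methyl group.** The aldehyde 17 is traced to the methyl lactone 15 by a Riley oxidation. In 15 the methyl group is the only unactivated allylic position on the disubstituted alkene terminus, because C9 already carries the acyloxy oxygen. The methyl group therefore can come from a cheap methyl-substituted diene.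

**O8 by oxygen insertion.** The C7–O8 and O8–C9 bonds of lactone 15 are cut back to the six-membered β,γ-unsaturated ketone 14 (Baeyer–Villiger oxidation, allylic C9 migrating). Ketone 14 comes from the conjugated enone 12 by deconjugation through its dienolate 13. This turns the medium-ring lactone into a cyclohexenone problem and places the C10=C11 double bond before the oxygen is inserted.

**C4 carbinol.** The acetonide of 12 is traced through alcohol 11, acetonide 10 and diol 9 to the spiro-epoxide 8, and then to the C4 ketone 7 by cutting the C4–CH2 bond (Corey–Chaykovsky epoxidation). This must be done while C5–H is activated by only one carbonyl, so it comes directly after ring construction. The axial C5–C7 bond of 7 should direct the methylene to the opposite face.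

**Key disconnection.** Cutting C5–C7 and C6–C11 of 7 opens ring B to the enone 4 and the silyloxy diene 6. One cycloaddition forms two C–C bonds, a ring and the C5/C6 relationship to C1 from a single stereocentre. It also delivers C7 already oxygenated and the future carboxyl carbon on C10.

**Precursors of the key step.** Enone 4 is cut at its C=C bond and at the bond β to the carbonyl to aldehyde 1 and enone 2 (enamine-catalysed Michael addition to 3, then aldol condensation). Diene 6 is the silyl dienol ether of enal 5.

**Acid half, acrylate.** The Cα=Cβ bond of ester 37 (and acid 38) is cut to aldehyde 33 and the stabilised ylide 36, made from 34 and 35. A stabilised, α-substituted ylide should give the E geometry and brings the protected hydroxymethyl group with it.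

**Acid half, ring.** The cis relationship of C1' and C6' is that of an endo Diels–Alder adduct. Ring atoms C1'–C6' of 27 are cut at C1'–C6' and C4'–C5' to the diene 23 and the acrylimide 26, whose auxiliary (from 24 and 25) sets the absolute configuration. The acyl group on C6' is then turned into isopropyl (28, 29, 30, 31), and the C1' arm is unmasked and oxidised (32, 33).

**Diene for the acid half.** Diene 23 is cut at its central C–C single bond to the vinyl bromide 20 (from 19) and the vinylstannane 21 (Stille coupling to 22, then etherification).

## Alternatives that were turned down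

**Alternative 1:** The disconnection is at the lactone C7–O8–C9 unit. The seven-membered lactone acetonide A1 (the same structure as 15) is traced to the cis-fused β,γ-unsaturated bicyclic ketone A2 (the same structure as 14). The forward key step is a Baeyer–Villiger oxidation with a silyl peroxide and a silyl triflate catalyst, in which the allylic C9 migrates.
- For it: the key step makes a ring that is actually present in the target, and the silyl peroxide leaves the alkene alone.
- Against it: as a strategy it does not say how A2, with four stereocentres on ring A and a cis ring fusion, is assembled. The regiochemistry (primary allylic C9 against secondary C5) is not fixed by the structure. The main risk falls late, on an advanced and isomerisation-prone β,γ-enone.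
- Comparison: the chosen strategy does not avoid this oxygen insertion (steps 10 and 11) and shares its uncertainty. Alternative 1 is stronger in that its key step forms a ring of the target, whereas the chosen key step forms a carbocycle that must later be expanded. In return the chosen strategy places its main risk at step 4, on cheap material, and solves the larger problem (two C–C bonds, ring B and the C5/C6 configuration from one bought stereocentre) in one operation.

**Alternative 2:** The six-membered carbocycle is disconnected by a Diels–Alder reaction between the terminal diene of the isopropyl triene A3 and the conjugated C=C bond of the allenoate A4 under a chiral boron Lewis acid. This gives the 2-methylenecyclohex-3-ene ester A5, meant to serve both halves.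
- For it: convergence and step economy. One catalytic, enantioselective step would feed both halves, and A5 already carries the oxygenated C9/C10 unit and an exocyclic methylene as a handle for C4. On step count it is stronger than the chosen route.
- Against it: A3 contains two 1,3-diene units and A4 two π bonds, so periselectivity and site selectivity must both be right. In A5 the isopropyl group sits on an sp2 carbon, so its stereocentre must be created later by a face-selective and chemoselective reduction in the presence of two other alkenes. The two halves need opposite outcomes there (trans in the lactone half, cis in the acid half). The acid half also lacks one carbon relative to the lactone half, so a degradation is needed.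
- Comparison: the chosen route is longer and uses two separate cycloadditions, but every stereocentre has a named controlling element (the C1 isopropyl group for the lactone half, the auxiliary and the endo rule for the acid half).

**Alternative 3:** Ring A is disconnected at C4–C5. A samarium-based one-electron reductant converts the α-bromo butyrolactone A7 into its enolate, which adds to the tethered α-alkoxy ketone and gives the cis-fused hydroxy bicyclic lactone A6.
- For it: the tertiary carbinol C4 and C5 are set in one chelation-controlled C–C bond formation, the primary oxygen arrives already differentiated, and no oxygen insertion with a regiochemical question is needed. On these points it is stronger than the chosen route, which needs three steps for C4 and then the insertion.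
- Against it: A6 is a five-membered lactone that contains only C7 and C11. C9, C10 and the carboxyl carbon must still be added by lactone opening, oxidation at C11, a Z-selective olefination and a seven-membered relactonisation. A7 already needs C1 and C6 set in an open-chain precursor, so two stereocentres must be made before the key step.
- Comparison: the chosen strategy brings in C7, C9, C10, C11 and the carboxyl carbon in one cycloaddition and buys only one stereocentre.

Key step: step 4

Remarks on the chemistry:
- Atom labels used throughout: C1–C6 for ring A (C1 isopropyl-bearing, C4 carbinol), C7, O8, C9, C10, C11 for ring B, C1'–C6' for the cyclohexene of the acid half, Cα and Cβ for the acrylate.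
- The (R)-configured prolinol ether in step 1 is assumed to deliver the (R)-aldehyde, by attack of the electrophile on the enamine face remote from the diarylmethyl group.
- The silyl group on the diene is triisopropylsilyl, chosen for stability to base and resistance to O-to-O migration in steps 5 and 6.
- Compounds 19, 21, 24, 25, 34 and 35 are taken as commercially available.

## Steps

Step 1
Reactants: 1 3-methylbutanal; 2 but-3-en-2-one
Product: 3 (R)-2-isopropyl-5-oxohexanal
Conditions: (R)-2-[methoxy(diphenyl)methyl]pyrrolidine (5 mol%), ethyl 3,4-dihydroxybenzoate (20 mol%), neat, 4 °C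
Reagents that add atoms: none
Why: Enamine-catalysed Michael addition; the (E)-enamine of 1 should add to 2 on the face remote from the diarylmethyl group, setting the isopropyl-bearing carbon (future C1) as R, while the catechol co-catalyst activates the enone by hydrogen bonding.

Step 2
Reactants: 3 (R)-2-isopropyl-5-oxohexanal
Product: 4 (R)-4-isopropylcyclohex-2-en-1-one
Conditions: LiOH (0.2 equiv), i-PrOH, rt
Reagents that add atoms: none
Why: Intramolecular aldol condensation of the methyl ketone enolate onto the aldehyde followed by dehydration; mild hydroxide at room temperature should leave the γ-stereocentre intact.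

Step 3
Reactants: 5 3-methylbut-2-enal
Product: 6 (E)-1-(triisopropylsilyloxy)-3-methylbuta-1,3-diene
Conditions: i-Pr3SiOTf, Et3N, Et2O, 0 °C → rt
Reagents that add atoms: triisopropylsilyl trifluoromethanesulfonate, CC(C)[Si](C(C)C)(C(C)C)OS(=O)(=O)C(F)(F)F
Why: Soft enolisation; O-silylation of the s-trans enal and γ-deprotonation by the amine should give the (E)-1-silyloxy diene, and any Z isomer cannot reach the s-cis form and stays inert in step 4.

Step 4
Reactants: 4 (R)-4-isopropylcyclohex-2-en-1-one; 6 (E)-1-(triisopropylsilyloxy)-3-methylbuta-1,3-diene
Product: 7 cis-fused octalone, 4-isopropyl-6-methyl-8-(triisopropylsilyloxy)-3,4,4a,5,8,8a-hexahydronaphthalen-1(2H)-one (ketone at C4; H5 and H6 cis; C6–C11 trans to isopropyl; silyloxy on C7 cis to C4 on ring B)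
Conditions: Et2AlCl (0.3 equiv), toluene, −78 → −20 °C; cold aqueous NaHCO3 quench
Reagents that add atoms: none
Why: Lewis-acid-accelerated, concerted but asynchronous normal-demand Diels–Alder reaction in which Et2AlCl binds the C4 carbonyl of 4 and lowers the enone LUMO. The closest known reaction type is the Lewis-acid-catalysed addition of 2-methylbutadiene-type dienes to 4-alkylcyclohex-2-enones, which gives cis-fused octalones. Ring B (C5, C7, C9, C10, C11, C6) closes by intermolecular suprafacial [4+2] cycloaddition, forming C5–C7 and C6–C11 together. C6 is controlled by the C1 isopropyl group, which is pseudo-equatorial on the half-chair and shields its own face, so the diene bonds anti to it; C5 follows from suprafacial addition (cis ring fusion); C7 follows from the endo transition state and is of no consequence because it becomes a carbonyl in step 9. The 1-silyloxy and 3-methyl groups both put the largest HOMO coefficient on the CH2 terminus, which bonds to the β-carbon C6, so oxygen ends on C7 and the methyl group on C10. The step needs facial selectivity anti to isopropyl and this regiochemistry, and both are secured by the substrate and the diene substitution. Sub-stoichiometric Lewis acid, low temperature and a cold basic quench should preserve the kinetic cis fusion and the β-silyloxy ketone.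

Step 5
Reactants: 7 cis-fused silyloxy octalone
Product: 8 spiro-epoxide at C4 (new CH2 axial and trans to C7; epoxide oxygen equatorial and cis to C7)
Conditions: Me3S+ I−, KN(SiMe3)2, THF, −10 → 0 °C
Reagents that add atoms: trimethylsulfonium iodide, C[S+](C)C.[I-]
Why: Corey–Chaykovsky epoxidation; dimethylsulfonium methylide adds irreversibly and axially to the C4 carbonyl from the convex face opposite to the axial C5–C7 bond, so C4 should be set as S (oxygen cis to C7), and addition at low temperature should outrun enolisation towards C5.

Step 6
Reactants: 8 spiro-epoxide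
Product: 9 diol (tertiary hydroxyl on C4 cis to C7, primary CH2OH axial)
Conditions: KOH, DMSO/H2O (4:1), 90 °C
Reagents that add atoms: water, O
Why: SN2 opening of the 2,2-disubstituted epoxide by hydroxide at the CH2 terminus; the C4–O bond is not broken, so the configuration from step 5 is kept, and the triisopropylsilyl ether should neither cleave nor migrate.

Step 7
Reactants: 9 diol
Product: 10 spiro-acetonide (2,2-dimethyl-1,3-dioxolane spiro-fused at C4)
Conditions: 2,2-dimethoxypropane, pyridinium p-toluenesulfonate (cat.), acetone, rt
Reagents that add atoms: 2,2-dimethoxypropane, COC(C)(C)OC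
Why: Acid-catalysed transacetalisation ties the tertiary and primary hydroxyls into a dioxolane that tolerates fluoride, oxidants, strong base and silyl Lewis acids.

Step 8
Reactants: 10 spiro-acetonide silyl ether
Product: 11 allylic alcohol (free hydroxyl on C7)
Conditions: Bu4NF, THF, 45 °C
Reagents that add atoms: none
Why: Fluoride-induced cleavage of the secondary silyl ether; nothing else in 10 is fluoride-labile.

Step 9
Reactants: 11 allylic alcohol
Product: 12 conjugated enone (C7 ketone, C9=C10 double bond, methyl on C10)
Conditions: Dess–Martin periodinane, NaHCO3, CH2Cl2, 0 °C → rt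
Reagents that add atoms: none
Why: Dess–Martin oxidation of the allylic alcohol under buffered, non-epimerising conditions; the C7 stereocentre from the cycloaddition is erased here.

Step 10
Reactants: 12 conjugated enone
Product: 14 β,γ-unsaturated ketone (C7 ketone, C9H2, C10=C11 double bond), via potassium dienolate 13 (not isolated)
Conditions: KOt-Bu (4 equiv), t-BuOH/THF, 0 °C; poured into cold aqueous AcOH; used crude
Reagents that add atoms: none
Why: Deconjugation through the extended dienolate: thermodynamic γ-deprotonation at ring carbon C11 gives the homoannular dienolate 13, and kinetic protonation at the α-carbon C9 gives the β,γ-enone, as in the conversion of 3-methylcyclohex-2-enones into their 3-ene isomers; the equatorial C4–O bond lies near the nodal plane of any C5 enolate, which should retard β-elimination.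

Step 11
Reactants: 14 β,γ-unsaturated ketone
Product: 15 seven-membered lactone acetonide (C5–C7(=O)–O8–C9H2–C10(CH3)=C11–C6)
Conditions: Me3SiOOSiMe3 (2.5 equiv), Me3SiOTf (0.2 equiv), CH2Cl2, −78 → −40 °C
Reagents that add atoms: bis(trimethylsilyl) peroxide, C[Si](C)(C)OO[Si](C)(C)C
Why: Baeyer–Villiger oxidation with a silyl peroxide that does not epoxidise alkenes; the peroxyketal should collapse with migration of the allylic C9, whose developing positive charge is stabilised by the C10=C11 π bond, whereas C5 is inductively deactivated by the C4–O bond. No stereocentre is touched.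

Step 12
Reactants: 15 lactone acetonide
Product: 17 lactone aldehyde (CHO on C10), via allylic alcohol 16 (not isolated)
Conditions: SeO2 (0.5 equiv), t-BuOOH (3 equiv), CH2Cl2, rt; filtration; then Dess–Martin periodinane, NaHCO3, CH2Cl2, 0 °C → rt
Reagents that add atoms: tert-butyl hydroperoxide, CC(C)(C)OO
Why: Riley allylic oxidation (ene reaction then [2,3] shift) at the methyl group, the only unactivated allylic position on the disubstituted terminus C10 since C9 bears the acyloxy oxygen and C6–H sits on the less substituted terminus; the second oxidant converges the alcohol/aldehyde mixture on the aldehyde.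

Step 13
Reactants: 17 lactone aldehyde acetonide
Product: 18 diol aldehyde (free tertiary hydroxyl on C4 and free CH2OH)
Conditions: AcOH/H2O/THF (3:1:1), 40 °C
Reagents that add atoms: none
Why: Acetal hydrolysis; the liberated CH2OH (axial on C4) and the lactone carbonyl carbon C7 (axial on C5) are trans-diaxial, so translactonisation to a five-membered lactone would need the unfavourable ring flip and should not compete.

Step 14
Reactants: 19 2-bromoprop-2-en-1-ol
Product: 20 (2-bromoallyloxy)(tert-butyl)dimethylsilane
Conditions: t-BuMe2SiCl, imidazole, CH2Cl2, 0 °C → rt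
Reagents that add atoms: tert-butyldimethylsilyl chloride, CC(C)(C)[Si](C)(C)Cl
Why: Standard silylation of a primary alcohol; this ether stays in place until the last step.

Step 15
Reactants: 20 (2-bromoallyloxy)(tert-butyl)dimethylsilane; 21 (E)-3-(tributylstannyl)prop-2-en-1-ol
Product: 22 (E)-4-[(tert-butyldimethylsilyloxy)methyl]penta-2,4-dien-1-ol
Conditions: Pd(PPh3)4 (5 mol%), CuI (10 mol%), CsF (2 equiv), DMF, 45 °C
Reagents that add atoms: none
Why: Stille coupling of a vinyl bromide with a vinylstannane at zerovalent palladium; both partners couple with retention, so the E geometry of 21 is carried into the diene.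

Step 16
Reactants: 22 dienol
Product: 23 (E)-diene 4-methoxybenzyl ether, PMBOCH2–CH=CH–C(=CH2)–CH2OSiMe2t-Bu
Conditions: NaH, 4-methoxybenzyl chloride, Bu4NI (cat.), THF, 0 °C → rt
Reagents that add atoms: 4-methoxybenzyl chloride, COc1ccc(CCl)cc1
Why: Williamson etherification; the benzyl-type ether withstands the aluminium, magnesium and titanium reagents that follow and is removable oxidatively beside the silyl ether.

Step 17
Reactants: 24 (S)-4-benzyl-oxazolidin-2-one; 25 acryloyl chloride
Product: 26 (S)-3-acryloyl-4-benzyl-oxazolidin-2-one
Conditions: n-BuLi, THF, −78 °C; then 25, −78 → 0 °C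
Reagents that add atoms: none
Why: N-acylation of the lithiated oxazolidinone; it gives the chelating dienophile for the auxiliary-controlled cycloaddition.

Step 18
Reactants: 23 diene 4-methoxybenzyl ether; 26 (S)-3-acryloyl-4-benzyl-oxazolidin-2-one
Product: 27 cycloadduct imide (cyclohexene with CH2OPMB on C1', CH2OSiMe2t-Bu on C3', N-acyloxazolidinone on C6'; C1' and C6' substituents cis)
Conditions: Et2AlCl (1.4 equiv), CH2Cl2, −78 °C
Reagents that add atoms: none
Why: Auxiliary-controlled Diels–Alder reaction of an N-acryloyl oxazolidinone; in the aluminium chelate (s-cis acryloyl) the benzyl group blocks one face so the diene adds to the other, which sets C6'; the endo transition state sets C1' cis to C6'; the 1- and 3-substituents of the diene both direct the acyl-bearing carbon next to C1'.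

Step 19
Reactants: 27 cycloadduct imide
Product: 28 N-methoxy-N-methylamide on C6'
Conditions: MeNH(OMe)·HCl, AlMe3, CH2Cl2, −10 °C → rt
Reagents that add atoms: N,O-dimethylhydroxylamine hydrochloride, CNOC.Cl
Why: Aluminium amide transamination of the imide at the exocyclic carbonyl releases the auxiliary without base, so the cis C6' centre α to the carbonyl is not epimerised.

Step 20
Reactants: 28 N-methoxy-N-methylamide
Product: 29 methyl ketone (acetyl on C6', cis to the C1' arm)
Conditions: MeMgBr, THF, 0 °C; cold 1 M HCl
Reagents that add atoms: methylmagnesium bromide, C[Mg]Br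
Why: Single addition to the N-methoxy-N-methylamide through the stable magnesium chelate; the ketone appears only on the cold acidic quench, which limits epimerisation.

Step 21
Reactants: 29 methyl ketone
Product: 30 isopropenyl compound (prop-1-en-2-yl on C6')
Conditions: Cp2TiMe2 (2.5 equiv), toluene, 65 °C, dark
Reagents that add atoms: dimethyltitanocene, [CH3-].[CH3-].[Ti+4].c1cc[cH-]c1.c1cc[cH-]c1
Why: Titanium carbene methylenation of the ketone under non-basic conditions, chosen over a phosphorus ylide because the cis α-centre of 29 epimerises easily under base.

Step 22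
Reactants: 30 isopropenyl compound
Product: 31 isopropyl compound (C1' CH2OPMB and C6' isopropyl cis)
Conditions: H2 (1 atm), RhCl(PPh3)3 (5 mol%), benzene/EtOH (1:1), rt
Reagents that add atoms: none
Why: Homogeneous hydrogenation with RhCl(PPh3)3 reduces the 1,1-disubstituted alkene much faster than the trisubstituted ring alkene and leaves the benzyl-type ether alone; no new stereocentre is formed.

Step 23
Reactants: 31 isopropyl compound
Product: 32 [(1R,6S)-3-[(tert-butyldimethylsilyloxy)methyl]-6-isopropylcyclohex-2-en-1-yl]methanol
Conditions: DDQ (1.2 equiv), CH2Cl2/pH 7 buffer (10:1), 0 °C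
Reagents that add atoms: none
Why: Oxidative cleavage of the 4-methoxybenzyl ether by hydride abstraction at the electron-rich benzylic position; the silyl ether and the alkene are unaffected.

Step 24
Reactants: 32 primary alcohol
Product: 33 (1R,6S)-3-[(tert-butyldimethylsilyloxy)methyl]-6-isopropylcyclohex-2-ene-1-carbaldehyde
Conditions: Dess–Martin periodinane, NaHCO3, CH2Cl2, 0 °C; used crude at once
Reagents that add atoms: none
Why: Buffered Dess–Martin oxidation to the β,γ-unsaturated, α-branched aldehyde; neutral conditions and immediate use guard against epimerisation at C1' and migration of the ring alkene.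

Step 25
Reactants: 34 methyl (triphenylphosphoranylidene)acetate (2 equiv); 35 (chloromethoxy)triisopropylsilane
Product: 36 methyl 2-(triphenylphosphoranylidene)-3-(triisopropylsilyloxy)propanoate
Conditions: toluene, rt → 40 °C; filtration of the phosphonium chloride
Reagents that add atoms: none
Why: C-alkylation of a stabilised ylide by an α-chloro ether followed by transylidation with the second equivalent of 34, the known route to α-(alkoxymethyl) stabilised ylides.

Step 26
Reactants: 33 aldehyde; 36 stabilised ylide
Product: 37 methyl (E)-3-[(1R,6S)-3-[(tert-butyldimethylsilyloxy)methyl]-6-isopropylcyclohex-2-en-1-yl]-2-[(triisopropylsilyloxy)methyl]acrylate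
Conditions: toluene, 50 °C
Reagents that add atoms: none
Why: Wittig olefination with a stabilised α-substituted ylide, which should place the ester trans to the ring substituent (E) under thermodynamic control of oxaphosphetane formation; the ylide is nearly neutral, so C1' should keep its configuration.

Step 27
Reactants: 37 methyl ester
Product: 38 (E)-3-[(1R,6S)-3-[(tert-butyldimethylsilyloxy)methyl]-6-isopropylcyclohex-2-en-1-yl]-2-[(triisopropylsilyloxy)methyl]acrylic acid
Conditions: LiOH·H2O, THF/MeOH/H2O (3:1:1), rt → 40 °C; then 1 M HCl to pH 3
Reagents that add atoms: lithium hydroxide, [Li+].[OH-]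
Why: Saponification of the methyl ester; hydroxide is too weak a base to remove the γ-hydrogen on C1', and primary silyl ethers survive these conditions.

Step 28
Reactants: 18 diol aldehyde; 38 bis-silylated acid
Product: 40 coupled ester aldehyde (acyl group of 38 on the CH2O arm of C4; tertiary hydroxyl free; CHO on C10), via mixed anhydride 39 (not isolated)
Conditions: 38, 2,4,6-trichlorobenzoyl chloride, Et3N, toluene, rt; then 18, DMAP (0.3 equiv), rt
Reagents that add atoms: none
Why: Yamaguchi esterification through the mixed anhydride; only the primary hydroxyl of 18 is acylated because the tertiary one is too hindered, and the E acrylate is the thermodynamic isomer and should not change.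

Step 29
Reactants: 40 coupled ester aldehyde
Product: 41 coupled ester acid (CO2H on C10; both silyl ethers in place)
Conditions: NaClO2, NaH2PO4, 2-methylbut-2-ene (excess), t-BuOH/H2O, 0 °C → rt
Reagents that add atoms: sodium chlorite, [Na+].[O-]Cl=O
Why: Pinnick oxidation converts only the aldehyde to the acid; the alkene scavenger removes hypochlorous acid and so protects the electron-rich ring alkene of the acid half.

Step 30
Reactants: 41 coupled ester acid
Product: 42 target compound
Conditions: HF·pyridine, pyridine, THF, 0 °C → rt
Reagents that add atoms: none
Why: Buffered fluoride cleavage of the two primary silyl ethers under weakly acidic, non-nucleophilic conditions that should spare the allylic lactone, the acrylate ester and the tertiary alcohol.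

## Compound list

1 | 3-methylbutanal | CC(C)CC=O | starting material
2 | but-3-en-2-one | CC(=O)C=C | starting material
3 | (R)-2-isopropyl-5-oxohexanal | O=C[C@H](CCC(C)=O)C(C)C | intermediate
4 | (R)-4-isopropylcyclohex-2-en-1-one | CC(C)[C@H]1CCC(=O)C=C1 | intermediate
5 | 3-methylbut-2-enal | CC(C)=CC=O | starting material
6 | (E)-1-(triisopropylsilyloxy)-3-methylbuta-1,3-diene | C=C(C)/C=C/O[Si](C(C)C)(C(C)C)C(C)C | intermediate
7 | cis-fused silyloxy octalone (endo adduct, C6–C11 trans to isopropyl) | CC(C)[C@H]1CCC(=O)[C@@H]2[C@H](O[Si](C(C)C)(C(C)C)C(C)C)C=C(C)C[C@H]12 | intermediate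
8 | C4 spiro-epoxide (oxygen cis to C7) | CC(C)[C@H]1CC[C@@]3(CO3)[C@@H]2[C@H](O[Si](C(C)C)(C(C)C)C(C)C)C=C(C)C[C@H]12 | intermediate
9 | C4 diol silyl ether | CC(C)[C@H]1CC[C@@](O)(CO)[C@@H]2[C@H](O[Si](C(C)C)(C(C)C)C(C)C)C=C(C)C[C@H]12 | intermediate
10 | spiro-acetonide silyl ether | CC(C)[C@H]1CC[C@@]3(COC(C)(C)O3)[C@@H]2[C@H](O[Si](C(C)C)(C(C)C)C(C)C)C=C(C)C[C@H]12 | intermediate
11 | spiro-acetonide allylic alcohol (hydroxyl on C7) | CC(C)[C@H]1CC[C@@]3(COC(C)(C)O3)[C@@H]2[C@H](O)C=C(C)C[C@H]12 | intermediate
12 | conjugated enone acetonide | CC(C)[C@H]1CC[C@@]3(COC(C)(C)O3)[C@@H]2C(=O)C=C(C)C[C@H]12 | intermediate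
13 | potassium dienolate of 12 | CC(C)[C@H]1CC[C@@]3(COC(C)(C)O3)[C@@H]2C([O-])=CC(C)=C[C@H]12.[K+] | intermediate
14 | β,γ-unsaturated ketone acetonide | CC(C)[C@H]1CC[C@@]3(COC(C)(C)O3)[C@@H]2C(=O)CC(C)=C[C@H]12 | intermediate
15 | seven-membered lactone acetonide (methyl on C10) | CC(C)[C@H]1CC[C@@]3(COC(C)(C)O3)[C@@H]2C(=O)OCC(C)=C[C@H]12 | intermediate
16 | lactone allylic alcohol (CH2OH on C10) | CC(C)[C@H]1CC[C@@]3(COC(C)(C)O3)[C@@H]2C(=O)OCC(CO)=C[C@H]12 | intermediate
17 | lactone aldehyde acetonide (CHO on C10) | CC(C)[C@H]1CC[C@@]3(COC(C)(C)O3)[C@@H]2C(=O)OCC(C=O)=C[C@H]12 | intermediate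
18 | lactone aldehyde diol | CC(C)[C@H]1CC[C@@](O)(CO)[C@@H]2C(=O)OCC(C=O)=C[C@H]12 | intermediate
19 | 2-bromoprop-2-en-1-ol | OCC(Br)=C | starting material
20 | (2-bromoallyloxy)(tert-butyl)dimethylsilane | C=C(Br)CO[Si](C)(C)C(C)(C)C | intermediate
21 | (E)-3-(tributylstannyl)prop-2-en-1-ol | OC/C=C/[Sn](CCCC)(CCCC)CCCC | starting material
22 | (E)-4-[(tert-butyldimethylsilyloxy)methyl]penta-2,4-dien-1-ol | OC/C=C/C(=C)CO[Si](C)(C)C(C)(C)C | intermediate
23 | (E)-diene 4-methoxybenzyl ether | COc1ccc(COC/C=C/C(=C)CO[Si](C)(C)C(C)(C)C)cc1 | intermediate
24 | (S)-4-benzyl-oxazolidin-2-one | O=C1N[C@@H](Cc2ccccc2)CO1 | starting material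
25 | acryloyl chloride | C=CC(=O)Cl | starting material
26 | (S)-3-acryloyl-4-benzyl-oxazolidin-2-one | C=CC(=O)N1[C@@H](Cc2ccccc2)COC1=O | intermediate
27 | cis cycloadduct imide | COc1ccc(COC[C@H]2C=C(CO[Si](C)(C)C(C)(C)C)CC[C@H]2C(=O)N3[C@@H](Cc4ccccc4)COC3=O)cc1 | intermediate
28 | cis N-methoxy-N-methylamide | COc1ccc(COC[C@H]2C=C(CO[Si](C)(C)C(C)(C)C)CC[C@H]2C(=O)N(C)OC)cc1 | intermediate
29 | cis methyl ketone | COc1ccc(COC[C@H]2C=C(CO[Si](C)(C)C(C)(C)C)CC[C@H]2C(C)=O)cc1 | intermediate
30 | cis isopropenyl compound | COc1ccc(COC[C@H]2C=C(CO[Si](C)(C)C(C)(C)C)CC[C@H]2C(C)=C)cc1 | intermediate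
31 | cis isopropyl compound | COc1ccc(COC[C@H]2C=C(CO[Si](C)(C)C(C)(C)C)CC[C@H]2C(C)C)cc1 | intermediate
32 | [(1R,6S)-3-[(tert-butyldimethylsilyloxy)methyl]-6-isopropylcyclohex-2-en-1-yl]methanol | OC[C@H]1C=C(CO[Si](C)(C)C(C)(C)C)CC[C@H]1C(C)C | intermediate
33 | (1R,6S)-3-[(tert-butyldimethylsilyloxy)methyl]-6-isopropylcyclohex-2-ene-1-carbaldehyde | O=C[C@H]1C=C(CO[Si](C)(C)C(C)(C)C)CC[C@H]1C(C)C | intermediate
34 | methyl (triphenylphosphoranylidene)acetate | COC(=O)C=P(c1ccccc1)(c1ccccc1)c1ccccc1 | starting material
35 | (chloromethoxy)triisopropylsilane | ClCO[Si](C(C)C)(C(C)C)C(C)C | starting material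
36 | methyl 2-(triphenylphosphoranylidene)-3-(triisopropylsilyloxy)propanoate | COC(=O)C(CO[Si](C(C)C)(C(C)C)C(C)C)=P(c1ccccc1)(c1ccccc1)c1ccccc1 | intermediate
37 | methyl (E)-acrylate of the acid half, bis-silyl ether | COC(=O)/C(CO[Si](C(C)C)(C(C)C)C(C)C)=C/[C@H]1C=C(CO[Si](C)(C)C(C)(C)C)CC[C@H]1C(C)C | intermediate
38 | (E)-acrylic acid of the acid half, bis-silyl ether | OC(=O)/C(CO[Si](C(C)C)(C(C)C)C(C)C)=C/[C@H]1C=C(CO[Si](C)(C)C(C)(C)C)CC[C@H]1C(C)C | intermediate
39 | mixed anhydride of 38 with 2,4,6-trichlorobenzoic acid | Clc1cc(Cl)c(C(=O)OC(=O)/C(CO[Si](C(C)C)(C(C)C)C(C)C)=C/[C@H]2C=C(CO[Si](C)(C)C(C)(C)C)CC[C@H]2C(C)C)c(Cl)c1 | intermediate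
40 | coupled ester aldehyde, bis-silyl ether | CC(C)[C@H]1CC[C@@](O)(COC(=O)/C(CO[Si](C(C)C)(C(C)C)C(C)C)=C/[C@H]3C=C(CO[Si](C)(C)C(C)(C)C)CC[C@H]3C(C)C)[C@@H]2C(=O)OCC(C=O)=C[C@H]12 | intermediate
41 | coupled ester acid, bis-silyl ether | CC(C)[C@H]1CC[C@@](O)(COC(=O)/C(CO[Si](C(C)C)(C(C)C)C(C)C)=C/[C@H]3C=C(CO[Si](C)(C)C(C)(C)C)CC[C@H]3C(C)C)[C@@H]2C(=O)OCC(C(=O)O)=C[C@H]12 | intermediate
42 | CNP0361406.10 | CC(C)[C@H]1CC[C@@](O)(COC(=O)/C(=C/[C@H]2C=C(CO)CC[C@H]2C(C)C)CO)[C@@H]2C(=O)OCC(C(=O)O)=C[C@H]12 | target

## Step count and least certain steps

Total: 30 steps. Longest linear sequence: 15 steps (1, 2, 4–13, 28–30). The branch through the acid half (14–16, 18–24, 26–30) is equally long.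

**Step 4 (key step).** The most likely failure is Lewis-acid-induced breakdown of the silyl dienol ether (desilylation or a stepwise Mukaiyama–Michael path without ring closure), with low conversion because 4 is only a moderate dienophile. Epimerisation at C5 or loss of silanol from the β-silyloxy ketone on prolonged contact with the Lewis acid is also possible.
Fallback: from 4, the same enone is combined with 2-methylbuta-1,3-diene under Et2AlCl catalysis, a closely precedented cycloaddition that gives the oxygen-free cis-fused octalone F1. Corey–Chaykovsky epoxidation as in step 5 would give the spiro-epoxide F2, hydroxide opening the diol F3, and acetalisation the acetonide F4. Allylic oxidation of F4 with CrO3·3,5-dimethylpyrazole in CH2Cl2 at −20 °C is expected to attack the ring CH2 next to the unsubstituted alkene carbon (C7) and give the β-methyl enone, which rejoins the route at 12.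

**Step 10.** The likely failure is deprotonation at C5 instead of, or in equilibrium with, the γ-position. This can lead to β-elimination of the C4 oxygen or epimerisation to the trans-fused ketone, and the β,γ-enone can reconjugate during work-up.
Fallback: from 12, acid-catalysed enol acetylation (isopropenyl acetate, catalytic p-toluenesulfonic acid, reflux) would give the extended dienol acetate F5. Treatment with NaBH4 in EtOH/THF at 0 °C cleaves the acetate and reduces the transient β,γ-unsaturated ketone faster than it reconjugates, giving the homoallylic alcohol F6 (configuration at C7 of no consequence). Dess–Martin oxidation under buffered conditions returns to 14 without any strong base.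

**Step 11.** The likely failure is migration of the secondary C5 instead of the primary allylic C9, which gives the regioisomeric lactone, or acid-induced reconjugation of the enone before oxygen transfer.
Fallback: from 14, the ketone is deprotonated at the doubly activated C9 (LiN(SiMe3)2, THF, −78 °C) and hydroxylated with 2-(phenylsulfonyl)-3-phenyloxaziridine to the α-hydroxy ketone F7 (configuration at C9 of no consequence). Glycol-type cleavage with NaIO4 in aqueous THF would give the seco acid with a (Z)-enal, F8. Reduction with NaBH4/CeCl3·7H2O in MeOH at −40 °C gives the hydroxy acid F9. Lactonisation with 2-chloro-1-methylpyridinium iodide and Et3N at high dilution closes the seven-membered ring and returns to 15 with unambiguous placement of O8.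

**Step 12.** The likely failure is sluggish ene reaction at an alkene deactivated by the allylic acyloxy group, with competing oxidation at C6–H or over-oxidation.
Fallback: from 15, epoxidation of C10=C11 (m-chloroperbenzoic acid, NaHCO3) would give the epoxide F10 (configuration of no consequence). Silyl triflate-mediated isomerisation (Me3SiOTf, 2,6-lutidine, then 1,8-diazabicyclo[5.4.0]undec-7-ene, then mild acid) gives the allylic alcohol with an exocyclic methylene, F11. Sulfenylation (PhSCl, Et3N) triggers a Mislow–Evans [2,3] shift to the allylic sulfoxide F12, which restores the C10=C11 double bond. A Pummerer reaction (trifluoroacetic anhydride, 2,6-lutidine, then aqueous NaHCO3) gives the aldehyde and returns to 17.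

**Step 26.** The likely failure is a slow reaction between the hindered ylide and the α-branched aldehyde, which gives time for epimerisation at C1' or migration of the ring alkene into conjugation with the aldehyde.
Fallback: from 33, the lithium enolate of methyl 3-(triisopropylsilyloxy)propanoate (LiN(i-Pr)2, THF, −78 °C) should add within minutes at low temperature to give the β-hydroxy ester F13. Acetylation (Ac2O, pyridine, DMAP) gives the acetate F14. Base-induced E1cB elimination (1,8-diazabicyclo[5.4.0]undec-7-ene, CH2Cl2, 0 °C) gives the thermodynamically preferred E ester and returns to 37.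

**Step 28.** The likely failure is slow acylation of the neopentyl-type primary hydroxyl. Prolonged contact with DMAP could then allow its conjugate addition to the enal with ionisation of the allylic lactone C9–O8 bond.
Fallback: from 38 and 18, the acid is converted into the acid chloride F15 with 1-chloro-N,N,2-trimethylprop-1-en-1-amine under neutral conditions. The diol 18 is converted into its dibutylstannylene acetal F16 (Bu2SnO, toluene, reflux with removal of water). Combining F15 and F16 in CH2Cl2 at 0 °C acylates the primary oxygen selectively without any nucleophilic amine, and aqueous work-up returns to 40.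

## Further compounds

F1 | step 4 | oxygen-free cis-fused octalone (adduct of 4 with 2-methylbuta-1,3-diene) | CC(C)[C@H]1CCC(=O)[C@@H]2CC=C(C)C[C@H]12
F2 | step 4 | C4 spiro-epoxide of F1 | CC(C)[C@H]1CC[C@@]3(CO3)[C@@H]2CC=C(C)C[C@H]12
F3 | step 4 | C4 diol from F2 | CC(C)[C@H]1CC[C@@](O)(CO)[C@@H]2CC=C(C)C[C@H]12
F4 | step 4 | spiro-acetonide of F3 | CC(C)[C@H]1CC[C@@]3(COC(C)(C)O3)[C@@H]2CC=C(C)C[C@H]12
F5 | step 10 | extended dienol acetate of 12 | CC(C)[C@H]1CC[C@@]3(COC(C)(C)O3)[C@@H]2C(OC(C)=O)=CC(C)=C[C@H]12
F6 | step 10 | homoallylic alcohol (C7 hydroxyl, C10=C11; C7 configuration not defined) | CC(C)[C@H]1CC[C@@]3(COC(C)(C)O3)[C@@H]2C(O)CC(C)=C[C@H]12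
F7 | step 11 | α-hydroxy ketone (hydroxyl on C9; C9 configuration not defined) | CC(C)[C@H]1CC[C@@]3(COC(C)(C)O3)[C@@H]2C(=O)C(O)C(C)=C[C@H]12
F8 | step 11 | seco acid (Z)-enal | CC(C)[C@H]1CC[C@@]3(COC(C)(C)O3)[C@H](C(=O)O)[C@@H]1/C=C(C)\C=O
F9 | step 11 | seco hydroxy acid | CC(C)[C@H]1CC[C@@]3(COC(C)(C)O3)[C@H](C(=O)O)[C@@H]1/C=C(C)\CO
F10 | step 12 | C10–C11 epoxide of 15 (epoxide configuration not defined) | CC(C)[C@H]1CC[C@@]3(COC(C)(C)O3)[C@@H]2C(=O)OCC4(C)OC4[C@H]12
F11 | step 12 | allylic alcohol with exocyclic methylene on C10 (C11 configuration not defined) | CC(C)[C@H]1CC[C@@]3(COC(C)(C)O3)[C@@H]2C(=O)OCC(=C)C(O)[C@H]12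
F12 | step 12 | allylic phenyl sulfoxide (sulfur configuration not defined) | CC(C)[C@H]1CC[C@@]3(COC(C)(C)O3)[C@@H]2C(=O)OCC(CS(=O)c4ccccc4)=C[C@H]12
F13 | step 26 | β-hydroxy ester (new centres not defined) | COC(=O)C(CO[Si](C(C)C)(C(C)C)C(C)C)C(O)[C@H]1C=C(CO[Si](C)(C)C(C)(C)C)CC[C@H]1C(C)C
F14 | step 26 | β-acetoxy ester (new centres not defined) | COC(=O)C(CO[Si](C(C)C)(C(C)C)C(C)C)C(OC(C)=O)[C@H]1C=C(CO[Si](C)(C)C(C)(C)C)CC[C@H]1C(C)C
F15 | step 28 | acid chloride of 38 | ClC(=O)/C(CO[Si](C(C)C)(C(C)C)C(C)C)=C/[C@H]1C=C(CO[Si](C)(C)C(C)(C)C)CC[C@H]1C(C)C
F16 | step 28 | dibutylstannylene acetal of 18 | CC(C)[C@H]1CC[C@@]3(CO[Sn](CCCC)(CCCC)O3)[C@@H]2C(=O)OCC(C=O)=C[C@H]12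
A1 | alternative 1 | seven-membered lactone acetonide | CC(C)[C@H]1CC[C@@]3(COC(C)(C)O3)[C@@H]2C(=O)OCC(C)=C[C@H]12
A2 | alternative 1 | cis-fused β,γ-unsaturated bicyclic ketone acetonide | CC(C)[C@H]1CC[C@@]3(COC(C)(C)O3)[C@@H]2C(=O)CC(C)=C[C@H]12
A3 | alternative 2 | isopropyl triene | C=C/C(C(C)C)=C/C=C1COC(C)(C)OC1
A4 | alternative 2 | ethyl buta-2,3-dienoate | C=C=CC(=O)OCC
A5 | alternative 2 | 2-methylenecyclohex-3-ene ester adduct | CC(C)C1=CCC(=C)[C@H](C(=O)OCC)[C@@H]1C=C2COC(C)(C)OC2
A6 | alternative 3 | cis-fused hydroxy bicyclic lactone | CC(C)[C@H]1CC[C@@](O)(COCc3ccc(OC)cc3)[C@@H]2C(=O)OC[C@H]12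
A7 | alternative 3 | α-bromo butyrolactone with tethered α-alkoxy ketone (C–Br configuration not defined) | CC(C)[C@@H](CCC(=O)COCc1ccc(OC)cc1)[C@H]1COC(=O)C1Br
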